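## Retrosynthetic overview

Ring labels: A is the dimethoxybenzene ring, B is the nitrogen ring, C is the naphthalene ring that carries the biaryl bond, and D is the methyl-bearing naphthalene ring.

1. Target 15 comes from the N-tosyl tetrahydroisoquinoline 14 by N–S cleavage as the last step.
2. 14 comes from the open-chain fluorobiaryl N,O-acetal 5 and senecioamide 8 in one flask. Ring D is built on ring C by an aryne/dienolate annulation, and ring B closes when the acid quench unmasks N–CH2OMe as an iminium ion.
3. 5 comes from 4, which comes from a three-component Catellani coupling of 1, 2 and 3. This step makes the C4–C4a bond and the biaryl bond while the axis is still unhindered. C-3 is bought in with the L-alanine-derived aziridine 2.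
4. Ring order: A and C are purchased, then D and B form in the same operation.

Assumption: the SMILES defines only C-3 (S) and no axial descriptor, so the (3S) compound counts as the target whatever the configuration of the hindered axis. A separable pair of atropisomers is expected.

## Route

Step 1
Reactants: 1 1-iodo-2,4-dimethoxybenzene; 2 (2S)-2-methyl-1-(4-methylbenzenesulfonyl)aziridine; 3 (2-fluoro-4-methoxyphenyl)boronic acid
Product: 4 N-[(2S)-1-(2'-fluoro-4,4',6-trimethoxy[1,1'-biphenyl]-2-yl)propan-2-yl]-4-methylbenzenesulfonamide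
Conditions: Pd(OAc)2 (5 mol %), XPhos (12 mol %), norbornene (1 equiv), K2CO3 (3 equiv), 2 (1.5 equiv), 3 (1.8 equiv), MeCN–H2O 20:1, 80 °C
Reagents that add atoms: none
Why: Catellani reaction (palladium/norbornene cooperative catalysis): zerovalent palladium inserts into the C–I bond of 1, norbornene relays the metal to the free ortho C–H, the resulting palladacycle of divalent palladium opens 2 by SN2 attack at its unsubstituted CH2 so that the stereocentre taken from L-alanine is never touched and stays S, and after norbornene extrusion the doubly ortho-substituted arylpalladium is intercepted by 3 in a Suzuki-type termination that is easy because ring C carries only a small fluorine next to the new bond.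

Step 2
Reactants: 4 N-[(2S)-1-(2'-fluoro-4,4',6-trimethoxy[1,1'-biphenyl]-2-yl)propan-2-yl]-4-methylbenzenesulfonamide
Product: 5 N-[(2S)-1-(2'-fluoro-4,4',6-trimethoxy[1,1'-biphenyl]-2-yl)propan-2-yl]-N-(methoxymethyl)-4-methylbenzenesulfonamide
Conditions: ClCH2OCH3 (1.5 equiv), K2CO3, DMF, 0 °C to rt; chromatography on Et3N-washed silica
Reagents that add atoms: chloromethyl methyl ether, COCCl
Why: N-alkylation of the acidic sulfonamide N–H by the SN1-like electrophile ClCH2OCH3 gives a base-stable N,O-acetal that removes the only acidic and aryne-reactive N–H and already carries the future C-1, with C-3 untouched.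

Step 3
Reactants: 6 3-methylbut-2-enoyl chloride; 7 diethylamine
Product: 8 N,N-diethyl-3-methylbut-2-enamide
Conditions: aq NaOH, CH2Cl2, 0 °C
Reagents that add atoms: none
Why: Schotten–Baumann acylation of a secondary amine by an acid chloride, fast at 0 °C and without stereochemical issues.

Step 4
Reactants: 5 N-[(2S)-1-(2'-fluoro-4,4',6-trimethoxy[1,1'-biphenyl]-2-yl)propan-2-yl]-N-(methoxymethyl)-4-methylbenzenesulfonamide; 8 N,N-diethyl-3-methylbut-2-enamide
Product: 14 (3S)-5-(4,5-dimethoxy-7-methylnaphthalen-1-yl)-6,8-dimethoxy-3-methyl-2-(4-methylbenzenesulfonyl)-1,2,3,4-tetrahydroisoquinoline, via lithium dienolate 9 (not isolated), via aryne 10 (not isolated), via lithium naphtholate 11 (not isolated), via methyl ether 12 (not isolated), via iminium ion 13 (not isolated)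
Conditions: 8 (3 equiv), LiN(i-Pr)2 (commercial solution, 5 equiv), THF, −78 °C; add 5, −78 °C to rt; Me2SO4 (excess), DMPU, rt to 40 °C; dilute with CH2Cl2, TFA (large excess), 0 °C to rt
Reagents that add atoms: dimethyl sulfate, COS(=O)(=O)OC
Why: Proposed new method: LiN(i-Pr)2 removes the proton between F and OMe of 5 and loss of LiF gives aryne 10, whose methoxy group polarises the triple bond so that the CH2 terminus of the chelated dienolate 9 adds at the carbon meta to OMe (next to the biaryl bond), the resulting ortho-methoxy aryllithium closes onto the amide carbonyl, expels LiNEt2 and tautomerises to naphtholate 11 (ring D), this is O-methylated in the flask to 12, and TFA then ionises the base-stable N,O-acetal to the N-sulfonyliminium ion 13, which attacks the only free position ortho to the side chain (para to OMe) and closes ring B without touching C-3; the closest known reaction types are the anionic aryne annulation of lithiated senecioamides to 3-methyl-1-naphthols and the N-sulfonyl Pictet–Spengler cyclisation, and what is new is running both in one flask on an aryne flanked by a bulky aryl group.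

Step 5
Reactants: 14 (3S)-5-(4,5-dimethoxy-7-methylnaphthalen-1-yl)-6,8-dimethoxy-3-methyl-2-(4-methylbenzenesulfonyl)-1,2,3,4-tetrahydroisoquinoline
Product: 15 (3S)-5-(4,5-dimethoxy-7-methylnaphthalen-1-yl)-6,8-dimethoxy-3-methyl-1,2,3,4-tetrahydroisoquinoline
Conditions: Mg turnings (10 equiv), MeOH, ultrasound, rt to 40 °C; aq NH4Cl
Reagents that add atoms: none
Why: Reductive N–S cleavage of an arenesulfonamide by single-electron transfer from magnesium in methanol, which leaves the aryl methyl ethers, the electron-rich naphthalene and the C-3 stereocentre untouched.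

## Compound list

1 | 1-iodo-2,4-dimethoxybenzene | COc1ccc(I)c(OC)c1 | starting material
2 | (2S)-2-methyl-1-(4-methylbenzenesulfonyl)aziridine | C[C@H]1CN1S(=O)(=O)c1ccc(C)cc1 | starting material
3 | (2-fluoro-4-methoxyphenyl)boronic acid | COc1ccc(B(O)O)c(F)c1 | starting material
4 | N-[(2S)-1-(2'-fluoro-4,4',6-trimethoxy[1,1'-biphenyl]-2-yl)propan-2-yl]-4-methylbenzenesulfonamide | COc1cc(OC)c(-c2ccc(OC)cc2F)c(C[C@H](C)NS(=O)(=O)c2ccc(C)cc2)c1 | intermediate
5 | N-(methoxymethyl) derivative of 4 | COc1cc(OC)c(-c2ccc(OC)cc2F)c(C[C@H](C)N(COC)S(=O)(=O)c2ccc(C)cc2)c1 | intermediate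
6 | 3-methylbut-2-enoyl chloride | CC(C)=CC(=O)Cl | starting material
7 | diethylamine | CCNCC | starting material
8 | N,N-diethyl-3-methylbut-2-enamide | CCN(CC)C(=O)C=C(C)C | intermediate
9 | lithium 1-(diethylamino)-3-methylbuta-1,3-dien-1-olate | [Li+].C=C(C)C=C([O-])N(CC)CC | intermediate
10 | aryne from 5 (2',3'-didehydro, fluoride lost) | COC1=CC=C(C#C1)c1c(OC)cc(OC)cc1C[C@H](C)N(COC)S(=O)(=O)c1ccc(C)cc1 | intermediate
11 | lithium 5-{2,4-dimethoxy-6-[(2S)-2-(N-methoxymethyl-4-methylbenzenesulfonamido)propyl]phenyl}-8-methoxy-3-methylnaphthalen-1-olate | [Li+].[O-]c1cc(C)cc2c(-c3c(OC)cc(OC)cc3C[C@H](C)N(COC)S(=O)(=O)c3ccc(C)cc3)ccc(OC)c12 | intermediate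
12 | N-[(2S)-1-[2-(4,5-dimethoxy-7-methylnaphthalen-1-yl)-3,5-dimethoxyphenyl]propan-2-yl]-N-(methoxymethyl)-4-methylbenzenesulfonamide | COc1cc(C)cc2c(-c3c(OC)cc(OC)cc3C[C@H](C)N(COC)S(=O)(=O)c3ccc(C)cc3)ccc(OC)c12 | intermediate
13 | N-methylidene N-sulfonyliminium ion from 12 | COc1cc(C)cc2c(-c3c(OC)cc(OC)cc3C[C@H](C)[N+](=C)S(=O)(=O)c3ccc(C)cc3)ccc(OC)c12 | intermediate
14 | (3S)-5-(4,5-dimethoxy-7-methylnaphthalen-1-yl)-6,8-dimethoxy-3-methyl-2-(4-methylbenzenesulfonyl)-1,2,3,4-tetrahydroisoquinoline | COc1cc(OC)c(-c2ccc(OC)c3c(OC)cc(C)cc23)c2c1CN(S(=O)(=O)c1ccc(C)cc1)[C@@H](C)C2 | intermediate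
15 | (3S)-5-(4,5-dimethoxy-7-methylnaphthalen-1-yl)-6,8-dimethoxy-3-methyl-1,2,3,4-tetrahydroisoquinoline | COc1cc(OC)c(-c2ccc(OC)c3c(OC)cc(C)cc23)c2c1CN[C@@H](C)C2 | target

## Step count and risks

Total steps: 5. Longest linear sequence: 4 (steps 1, 2, 4, 5).

**Step 4.** The aryl group next to the aryne may slow or misdirect the addition of 9. The one-flask methylation of the chelated naphtholate may also be sluggish. The fallback swaps the roles of the partners, so that a small unhindered aryne is attacked and ring A carries the dienolate. It sets out from 1 and 2 and comes back at 12.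
- A Catellani coupling of 1 and 2 that ends in a Heck reaction with purchased methyl but-3-enoate gives methyl (3E)-4-{2,4-dimethoxy-6-[(2S)-2-(4-methylbenzenesulfonamido)propyl]phenyl}but-3-enoate F3.
- ClCH2OCH3 and K2CO3 give its N-methoxymethyl derivative F4.
- LiN(i-Pr)2 turns F4 into the extended lithium dienolate F5. In the same flask it turns purchased 1-bromo-3-methoxy-5-methylbenzene into 3-methoxy-5-methylbenzyne F6.
- The aryl-bearing terminus of F5 adds meta to the methoxy group of F6, and the aryllithium closes onto the ester. This gives the lithium 4-aryl-8-methoxy-6-methylnaphthalen-1-olate F7, so ring C is now the ring that is formed.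
- Me2SO4 converts F7 into 12, and TFA finishes as in step 4.

**Step 1.** Intramolecular C–N closure to an indoline, or direct Suzuki coupling of 1, may outrun the three-component path. The fallback builds the same bonds one at a time. It sets out from 2 and comes back at 4.
- Purchased 3,5-dimethoxyphenylmagnesium bromide with catalytic CuI opens 2 at CH2 to give N-[(2S)-1-(3,5-dimethoxyphenyl)propan-2-yl]-4-methylbenzenesulfonamide F1.
- N-iodosuccinimide in MeCN iodinates para to one methoxy group and ortho to the side chain, giving N-[(2S)-1-(2-iodo-3,5-dimethoxyphenyl)propan-2-yl]-4-methylbenzenesulfonamide F2.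
- A Suzuki coupling of F2 with 3 (Pd(OAc)2, SPhos, K3PO4, toluene–H2O, 90 °C) gives 4.

**Step 5.** The dialkyl tosylamide may be reduced only slowly, or the benzylic C–N bond may suffer. The fallback replaces electron transfer by elimination followed by reduction. It sets out from 14 and comes back at 15.
- KOtBu in DMSO at rt for a short time, to avoid azaallyl racemisation, removes a benzylic C-1 proton and expels sulfinate. This gives (3S)-5-(4,5-dimethoxy-7-methylnaphthalen-1-yl)-6,8-dimethoxy-3-methyl-3,4-dihydroisoquinoline F8.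
- NaBH4 in MeOH reduces the C=N bond of F8 to 15 without creating a new stereocentre.

## Further compounds

F1 | step 1 | N-[(2S)-1-(3,5-dimethoxyphenyl)propan-2-yl]-4-methylbenzenesulfonamide | COc1cc(OC)cc(C[C@H](C)NS(=O)(=O)c2ccc(C)cc2)c1
F2 | step 1 | N-[(2S)-1-(2-iodo-3,5-dimethoxyphenyl)propan-2-yl]-4-methylbenzenesulfonamide | COc1cc(OC)c(I)c(C[C@H](C)NS(=O)(=O)c2ccc(C)cc2)c1
F3 | step 4 | methyl (3E)-4-{2,4-dimethoxy-6-[(2S)-2-(4-methylbenzenesulfonamido)propyl]phenyl}but-3-enoate | COC(=O)C/C=C/c1c(OC)cc(OC)cc1C[C@H](C)NS(=O)(=O)c1ccc(C)cc1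
F4 | step 4 | N-methoxymethyl derivative of F3 | COC(=O)C/C=C/c1c(OC)cc(OC)cc1C[C@H](C)N(COC)S(=O)(=O)c1ccc(C)cc1
F5 | step 4 | extended lithium dienolate of F4 | [Li+].COC([O-])=C/C=C/c1c(OC)cc(OC)cc1C[C@H](C)N(COC)S(=O)(=O)c1ccc(C)cc1
F6 | step 4 | 3-methoxy-5-methylbenzyne | COC1=CC(C)=CC#C1
F7 | step 4 | lithium 4-{2,4-dimethoxy-6-[(2S)-2-(N-methoxymethyl-4-methylbenzenesulfonamido)propyl]phenyl}-8-methoxy-6-methylnaphthalen-1-olate | [Li+].[O-]c1ccc(-c2c(OC)cc(OC)cc2C[C@H](C)N(COC)S(=O)(=O)c2ccc(C)cc2)c2cc(C)cc(OC)c12
F8 | step 5 | (3S)-5-(4,5-dimethoxy-7-methylnaphthalen-1-yl)-6,8-dimethoxy-3-methyl-3,4-dihydroisoquinoline | COc1cc(OC)c(-c2ccc(OC)c3c(OC)cc(C)cc23)c2c1C=N[C@@H](C)C2
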